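## The problem

Target 25 is a single 1,2-dioxane (O1, O2, C3, C4, C5, C6) whose C3 is a methyl peroxyketal carrying a linear sixteen-carbon chain with a conjugated (E)-enyne, and whose C6 carries an acetic acid arm (C7, C8). Of its two stereocentres, C6 (S) is a secondary peroxy carbon that cannot be corrected once made, whereas C3 (R) is a ketal carbon that can exchange its methoxy group in acidic methanol. The (3R,6S) isomer is the chair with the methoxy group axial and both carbon substituents equatorial, so C6 can steer C3 by equilibration, but C3 cannot steer C6. The O–O bond does not tolerate reductants, hydrogenation, low-valent metals at elevated temperature or strong base (Kornblum–DeLaMare fragmentation through C6–H); the ketal is acid-labile, the β-peroxy carboxyl arm can eliminate under base, and the enyne alkene does not survive ozone. The peroxide therefore has to come late, the enyne later still, and everything after ring formation has to be mild. The enabling feature is that C6 carries O1 and, two carbons along the arm at C8, a second oxygen: the unit C6–C7–C8–O is what remains when a 2-substituted oxetane is opened at its substituted carbon. The nucleophile for that opening, a hydroperoxy oxygen on C3, is placed so that the new ring has six members and the closure is a 6-exo-tet substitution.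

## Retrosynthesis

**Enyne and acid.** Acid 25 is taken back to the primary alcohol 23 (oxidation level only, through aldehyde 24). The bond between the alkyne terminus and the alkene is then cut, giving the terminal alkyne 19 and (E)-1-iodoundec-1-ene 22. This cut is preferred to carrying the whole chain, because the enyne alkene would not survive the ozonolysis that installs the peroxide. The forward Sonogashira coupling must run at room temperature on a dialkyl peroxide. Iodide 22 comes from undec-1-yne 20 through the alkenylzirconocene 21.

**Peroxide ring (key cut).** The O1–C6 bond of 19 is cut, and the C8 hydroxyl is tied back to C6 as an oxetane, giving the hydroperoxy ketal 17. Cutting C3–O2 instead would require an enantiopure secondary hydroperoxide, and cutting O1–O2 has no dependable forward reaction. The chosen cut stores the arm oxygen as the leaving group and uses ring strain as the driving force. The forward reaction must be a clean backside attack at the substituted oxetane carbon. Because C3 of 17 cannot be controlled when it is made, part of the material closes to the (3S,6S) epimer 18, which acidic methanol funnels to 19 in the same flask.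

**Hydroperoxy ketal.** Both C3–O bonds of 17 are cut back to the 1,1-disubstituted alkene 14, by way of the primary ozonide 15 and the carbonyl oxide 16. Ozonolysis in methanol builds the methoxy hydroperoxide at −78 °C without acid, so the oxetane is untouched. The forward step asks that ozone take the alkene and leave the terminal alkyne.

**Oxetane.** The O–C8 bond of 14 is cut to the monotosylate 12 of the 1,3-diol 11 (ring closure passes through the silylated oxetane 13). The stereogenic C–O bond is not touched, so the configuration of the diol is carried into the oxetane.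

**Carbon chain.** The diol 11 is protected as the benzylidene acetal 10. The C3–C4 bond of 10 (an sp2–sp3 bond) is cut to the vinyl bromide 8 and the alkylborane 9, which comes from the vinyl dioxane 4. The neighbouring C4–C5 cut would mean alkylating a ketone enolate with a sluggish β-alkoxy iodide and then methylenating. The chosen cut delivers the 1,1-disubstituted alkene directly.

**Building blocks.** Vinyl dioxane 4 comes from aldehyde 3, alcohol 2 and (S)-butane-1,2,4-triol 1, which supplies C5–C8 and the C6 oxygen stereocentre. Bromide 8 comes from (4-bromobut-1-ynyl)trimethylsilane 5 (through Grignard reagent 7) and 2,3-dibromoprop-1-ene 6.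

## Roads not taken

**Alternative 1:** Both peroxide C–O bonds (C3–O2 and C6–O1) are cut at once, back to the 2-alkylfuran tert-butyl-[4-(furan-2-yl)butoxy]-diphenylsilane A1. Forward, sensitised photo-oxygenation adds singlet oxygen across the furan 2- and 5-positions to give the bicyclic endoperoxide A2.
- Merits: the peroxide ring is formed in one step from a trivially made substrate, with oxygen as the reagent and no ozone or isolated hydroperoxide.
- Weak points: A2 is racemic, since nothing in A1 differentiates the furan faces. Its C6 is an acetal carbon bearing hydrogen, at the wrong oxidation level and without the two-carbon arm. Reaching the target would need methanolysis at C3 with the peroxide bridge kept, although methanol normally opens such adducts to a hydroperoxide on a dihydrofuran. It would also need a C–C bond formed at a peroxy-acetal carbon with only relative stereocontrol, and saturation of C4=C5 without touching O–O.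
- Comparison: this road reaches a peroxide faster and with a safer oxidant. The chosen plan reaches its first peroxide only in step 9, but every carbon and the absolute configuration at C6 are then already in place.

**Alternative 2:** The O1–O2 bond is cut, back to the hydroxy ketone methyl (3S)-10-[tert-butyl(diphenyl)silyl]oxy-3-hydroxy-6-oxodecanoate A3. Forward, KHSO5 is meant to convert the ketone into a dioxirane whose oxygen is attacked by the C6 hydroxyl, giving the dioxanol A4.
- Merits: the substrate is stable, C6 is used with retention, the arm is already an ester, and no ozone is needed. In these respects it is better than the chosen plan, which must oxidise C8 at the end.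
- Weak points: attack of an alcohol oxygen on a dioxirane oxygen to form O–O has no mechanistic support, and dioxiranes oxidise secondary alcohols at C–H. A3 is largely held as a five-membered cyclic hemiketal, which removes the ketone. Peroxymonosulfate also promotes Baeyer–Villiger oxidation. After the ring there remain methylation of the hemiketal and four steps to turn the silyloxybutyl chain into the enyne in the presence of a β-peroxy ester.
- Comparison: the chosen plan sets against the attractive substrate a ring-forming step of a known reaction class.

**Alternative 3:** The C3–O2 bond is cut, back to the open-chain hydroperoxide methyl (3S,12E)-3-hydroperoxy-6,6-dimethoxydocos-12-en-10-ynoate A5. Forward, acid in methanol ionises the dimethyl ketal and the hydroperoxy group closes reversibly onto C3, giving the ester A6.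
- Merits: this is the most convergent road. The whole chain and the ester are in place before ring closure, C3 is set thermodynamically within the ring-forming event itself (the chosen plan needs a second stage in step 10 for that), and only an ester hydrolysis follows.
- Weak points: it needs an enantiopure secondary hydroperoxide β to an ester. Making it by intermolecular displacement of a secondary sulfonate with a peroxide nucleophile competes with elimination to the conjugated enoate and with erosion of configuration. A5 is base-sensitive, and the closing saponification of A6 exposes a β-peroxy ester to hydroxide. The enyne must also be present when the peroxide is introduced, which narrows the choice of methods.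
- Comparison: the chosen plan pays with a coupling and an oxidation after the ring. In return it makes the C6–O bond intramolecularly on a strained ether where no elimination pathway exists, and reaches the acid without base.

Key step: step 10

## Route

Assumption: ozonolysis creates C3 without control, so 17 stands for material of both configurations at C3 and is drawn as the 3R epimer, which maps directly onto the target. The two portions are not separated; they are carried into step 10 together and converge there.

Step 1
Reactants: 1 (2S)-butane-1,2,4-triol
Product: 2 [(2S,4S)-2-phenyl-1,3-dioxan-4-yl]methanol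
Conditions: PhCH(OMe)2, CSA (cat.), CH2Cl2, rt
Reagents that add atoms: benzaldehyde dimethyl acetal, COC(OC)c1ccccc1
Why: Thermodynamic acetalisation favours the six-membered 1,3-dioxane across the C2 and C4 hydroxyls with phenyl and hydroxymethyl both equatorial, leaving the C1 hydroxyl free; the acetal carbon is set by this equatorial preference.

Step 2
Reactants: 2 [(2S,4S)-2-phenyl-1,3-dioxan-4-yl]methanol
Product: 3 (2S,4S)-2-phenyl-1,3-dioxane-4-carbaldehyde
Conditions: (COCl)2, DMSO, CH2Cl2, −78 °C; Et3N, −78 → 0 °C
Reagents that add atoms: none
Why: Swern oxidation of a primary alcohol; the low temperature and immediate use of the crude α-alkoxy aldehyde should keep the adjacent stereocentre intact.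

Step 3
Reactants: 3 (2S,4S)-2-phenyl-1,3-dioxane-4-carbaldehyde
Product: 4 (2S,4S)-4-ethenyl-2-phenyl-1,3-dioxane
Conditions: Ph3PCH3Br, KN(SiMe3)2, THF, −78 → 0 °C
Reagents that add atoms: methyltriphenylphosphonium bromide, C[P+](c1ccccc1)(c1ccccc1)c1ccccc1.[Br-]
Why: Wittig methylenation with a non-stabilised ylide is fast at low temperature, so the α-alkoxy aldehyde should be consumed before it can epimerise.

Step 4
Reactants: 5 (4-bromobut-1-ynyl)trimethylsilane; 6 2,3-dibromoprop-1-ene
Product: 8 (6-bromohept-6-en-1-ynyl)trimethylsilane, via Grignard reagent 7 (not isolated)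
Conditions: Mg, THF, rt; then 6, CuI (cat.), THF, −20 °C → rt
Reagents that add atoms: none
Why: Copper-catalysed coupling of a primary Grignard reagent with the allylic bromide of 2,3-dibromopropene is the standard route to 2-bromo-1-alkenes; the vinylic bromide is inert, both allylic termini give the same product, and the silyl group masks the acidic alkyne hydrogen.

Step 5
Reactants: 4 (2S,4S)-4-ethenyl-2-phenyl-1,3-dioxane; 8 (6-bromohept-6-en-1-ynyl)trimethylsilane
Product: 10 trimethyl-[6-methylidene-8-[(2S,4R)-2-phenyl-1,3-dioxan-4-yl]oct-1-ynyl]silane, via alkylborane 9 (not isolated)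
Conditions: 9-BBN, THF, 0 °C → rt; then aq. Cs2CO3, 8, Pd(dppf)Cl2 (cat.), AsPh3 (cat.), DMF, rt
Reagents that add atoms: none
Why: B-alkyl Suzuki–Miyaura coupling: 9-BBN adds to the terminal carbon of the vinyl group, residual borane is destroyed by the aqueous base before 8 is added, and zerovalent palladium joins the primary alkyl group to the vinyl bromide to give the 1,1-disubstituted alkene directly; the dioxane stereocentre is not involved (its descriptor changes only through priorities).

Step 6
Reactants: 10 trimethyl-[6-methylidene-8-[(2S,4R)-2-phenyl-1,3-dioxan-4-yl]oct-1-ynyl]silane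
Product: 11 (3R)-6-methylidene-11-(trimethylsilyl)undec-10-yne-1,3-diol
Conditions: CSA (cat.), MeOH, rt
Reagents that add atoms: none
Why: Acid-catalysed transacetalisation to methanol releases the 1,3-diol; the catalytic acid at room temperature should leave the isolated 1,1-disubstituted alkene and the alkynylsilane untouched.

Step 7
Reactants: 11 (3R)-6-methylidene-11-(trimethylsilyl)undec-10-yne-1,3-diol
Product: 12 [(3R)-3-hydroxy-6-methylidene-11-(trimethylsilyl)undec-10-ynyl] 4-methylbenzenesulfonate
Conditions: TsCl (1.05 equiv), Et3N, DMAP (cat.), CH2Cl2, 0 °C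
Reagents that add atoms: 4-methylbenzenesulfonyl chloride, Cc1ccc(cc1)S(Cl)(=O)=O
Why: Selective sulfonylation of the primary over the secondary hydroxyl of a 1,3-diol on steric grounds, with the reagent limited to one equivalent at low temperature.

Step 8
Reactants: 12 [(3R)-3-hydroxy-6-methylidene-11-(trimethylsilyl)undec-10-ynyl] 4-methylbenzenesulfonate
Product: 14 (2R)-2-(3-methylideneoct-7-ynyl)oxetane, via silylated oxetane 13 (not isolated)
Conditions: KOtBu (2.2 equiv), THF, 0 °C → rt; then MeOH, rt
Reagents that add atoms: none
Why: Intramolecular Williamson etherification (4-exo-tet) of the secondary alkoxide onto the primary tosylate closes the oxetane without touching the stereogenic C–O bond; adding methanol to the excess alkoxide then cleaves the alkynyl–silicon bond to free the terminal alkyne.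

Step 9
Reactants: 14 (2R)-2-(3-methylideneoct-7-ynyl)oxetane
Product: 17 (2R)-2-[(3R)-3-hydroperoxy-3-methoxyoct-7-ynyl]oxetane, via primary ozonide 15 (not isolated), via carbonyl oxide 16 (not isolated)
Conditions: O3, CH2Cl2/MeOH, −78 °C, Sudan Red 7B end-point; N2 purge; concentration below rt, no reductant
Reagents that add atoms: ozone, [O-][O+]=O; methanol, CO
Why: Ozonolysis of a 1,1-disubstituted alkene in methanol: the primary ozonide cleaves to formaldehyde and the more substituted carbonyl oxide, which methanol traps as the methoxy hydroperoxide. The electron-rich alkene reacts with ozone far faster than a terminal alkyne, and the dye end-point guards against over-ozonation. The new ketal centre forms without control, so 17 stands for both configurations at C3.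

Step 10
Reactants: 17 (2R)-2-[(3R)-3-hydroperoxy-3-methoxyoct-7-ynyl]oxetane
Product: 19 2-[(3R,6S)-3-methoxy-3-(pent-4-ynyl)-1,2-dioxan-6-yl]ethanol, via (3S,6S)-epimer 18 (not isolated)
Conditions: Yb(OTf)3 (cat.), CH2Cl2, 0 °C → rt, high dilution; then MeOH, CSA (cat.), rt; chromatography, residual epimer resubmitted to the second stage
Reagents that add atoms: methanol, CO
Why: Coordination of Yb(OTf)3 to the oxetane oxygen polarises the ring C–O bond at the substituted carbon, and the terminal hydroperoxide oxygen displaces that oxygen from the rear, forming O1–C6 and leaving the former ring oxygen as the 2-hydroxyethyl arm after proton transfer. The closest known reaction type is the intramolecular ring opening of oxetanes by hydroperoxides and hydroperoxy ketals under Lewis acid catalysis, which delivers 1,2-dioxolanes and 1,2-dioxanes. The single ring is closed in the 6-exo-tet mode. The new stereocentre C6 is controlled by the oxetane carbon that stems from C2 of triol 1, and backside attack inverts it to 6S. Regioselectivity follows from ring size, since the oxetane CH2 could only be reached through an eight-membered transition state, and chemoselectivity from the hydroperoxy oxygen being far more nucleophilic than the ketal methoxy oxygen. A mild lanthanide triflate is chosen so that the secondary oxetane carbon reacts by substitution with inversion and the ketal carbon is not ionised in the first stage. C3 is a spectator in the ring closure, so the 3R portion of 17 gives 19 directly and the 3S portion gives the epimer 18. In the second stage, acid-catalysed exchange of the ketal methoxy group with methanol (reversible ionisation at C3) should funnel 18 to 19, the chair with axial methoxy (anomeric effect) and both carbon substituents equatorial.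

Step 11
Reactants: 20 undec-1-yne
Product: 22 (E)-1-iodoundec-1-ene, via alkenylzirconocene 21 (not isolated)
Conditions: Cp2Zr(H)Cl, THF, rt; then I2, 0 °C
Reagents that add atoms: iodine, II
Why: Hydrozirconation adds Zr–H syn across the terminal alkyne with zirconium at the terminal carbon, and iodinolysis of the C–Zr bond proceeds with retention, which fixes the E geometry.

Step 12
Reactants: 19 2-[(3R,6S)-3-methoxy-3-(pent-4-ynyl)-1,2-dioxan-6-yl]ethanol; 22 (E)-1-iodoundec-1-ene
Product: 23 2-[(3R,6S)-3-[(E)-hexadec-6-en-4-ynyl]-3-methoxy-1,2-dioxan-6-yl]ethanol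
Conditions: Pd(PPh3)4 (cat.), CuI (cat.), Et3N, THF, rt, degassed
Reagents that add atoms: none
Why: Sonogashira coupling of a terminal alkyne with a vinyl iodide runs at room temperature with retention of alkene geometry; an unactivated dialkyl peroxide should tolerate the zerovalent palladium catalyst and the amine under these conditions, and the free hydroxyl does not interfere.

Step 13
Reactants: 23 2-[(3R,6S)-3-[(E)-hexadec-6-en-4-ynyl]-3-methoxy-1,2-dioxan-6-yl]ethanol
Product: 25 2-[(3R,6S)-3-[(E)-hexadec-6-en-4-ynyl]-3-methoxy-1,2-dioxan-6-yl]acetic acid, via aldehyde 24 (not isolated)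
Conditions: TEMPO (cat.), PhI(OAc)2, MeCN/H2O, 0 °C → rt
Reagents that add atoms: water, O
Why: Oxoammonium-mediated oxidation of the primary alcohol to the aldehyde, whose hydrate is oxidised on to the acid in the same flask; the conditions are non-basic and non-reducing, so the peroxide, the ketal and the enyne should persist and neither stereocentre is touched.

## Compound list

1 | (2S)-butane-1,2,4-triol | OCC[C@H](O)CO | starting material
2 | [(2S,4S)-2-phenyl-1,3-dioxan-4-yl]methanol | OC[C@@H]1CCO[C@H](c2ccccc2)O1 | intermediate
3 | (2S,4S)-2-phenyl-1,3-dioxane-4-carbaldehyde | O=C[C@@H]1CCO[C@H](c2ccccc2)O1 | intermediate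
4 | (2S,4S)-4-ethenyl-2-phenyl-1,3-dioxane | C=C[C@@H]1CCO[C@H](c2ccccc2)O1 | intermediate
5 | (4-bromobut-1-ynyl)trimethylsilane | C[Si](C)(C)C#CCCBr | starting material
6 | 2,3-dibromoprop-1-ene | BrCC(Br)=C | starting material
7 | [4-(trimethylsilyl)but-3-ynyl]magnesium bromide (not isolated) | C[Si](C)(C)C#CCC[Mg]Br | intermediate
8 | (6-bromohept-6-en-1-ynyl)trimethylsilane | C[Si](C)(C)C#CCCCC(Br)=C | intermediate
9 | 9-[2-[(2S,4R)-2-phenyl-1,3-dioxan-4-yl]ethyl]-9-borabicyclo[3.3.1]nonane (not isolated) | B1(CC[C@@H]2CCO[C@H](c3ccccc3)O2)C2CCCC1CCC2 | intermediate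
10 | trimethyl-[6-methylidene-8-[(2S,4R)-2-phenyl-1,3-dioxan-4-yl]oct-1-ynyl]silane | C[Si](C)(C)C#CCCCC(=C)CC[C@@H]1CCO[C@H](c2ccccc2)O1 | intermediate
11 | (3R)-6-methylidene-11-(trimethylsilyl)undec-10-yne-1,3-diol | C[Si](C)(C)C#CCCCC(=C)CC[C@@H](O)CCO | intermediate
12 | [(3R)-3-hydroxy-6-methylidene-11-(trimethylsilyl)undec-10-ynyl] 4-methylbenzenesulfonate | C[Si](C)(C)C#CCCCC(=C)CC[C@@H](O)CCOS(=O)(=O)c1ccc(C)cc1 | intermediate
13 | trimethyl-[6-methylidene-8-[(2R)-oxetan-2-yl]oct-1-ynyl]silane (not isolated) | C[Si](C)(C)C#CCCCC(=C)CC[C@H]1OCC1 | intermediate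
14 | (2R)-2-(3-methylideneoct-7-ynyl)oxetane | C#CCCCC(=C)CC[C@H]1OCC1 | intermediate
15 | (2R)-2-[2-[4-(pent-4-ynyl)-1,2,3-trioxolan-4-yl]ethyl]oxetane, primary ozonide, both ring epimers (not isolated) | C#CCCCC1(CC[C@H]2OCC2)COOO1 | intermediate
16 | 1-[(2R)-oxetan-2-yl]oct-7-yn-3-one O-oxide, carbonyl oxide (not isolated) | C#CCCCC(=[O+][O-])CC[C@H]1OCC1 | intermediate
17 | (2R)-2-[(3R)-3-hydroperoxy-3-methoxyoct-7-ynyl]oxetane (material of both configurations at C3; the 3R form is drawn) | C#CCCC[C@@](OC)(OO)CC[C@H]1OCC1 | intermediate
18 | 2-[(3S,6S)-3-methoxy-3-(pent-4-ynyl)-1,2-dioxan-6-yl]ethanol (not isolated) | C#CCCC[C@@]1(OC)CC[C@@H](CCO)OO1 | intermediate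
19 | 2-[(3R,6S)-3-methoxy-3-(pent-4-ynyl)-1,2-dioxan-6-yl]ethanol | C#CCCC[C@]1(OC)CC[C@@H](CCO)OO1 | intermediate
20 | undec-1-yne | C#CCCCCCCCCC | starting material
21 | chlorobis(cyclopentadienyl)[(E)-undec-1-enyl]zirconium (not isolated) | CCCCCCCCC/C=C/[Zr](Cl)(C1C=CC=C1)C1C=CC=C1 | intermediate
22 | (E)-1-iodoundec-1-ene | CCCCCCCCC/C=C/I | intermediate
23 | 2-[(3R,6S)-3-[(E)-hexadec-6-en-4-ynyl]-3-methoxy-1,2-dioxan-6-yl]ethanol | CCCCCCCCC/C=C/C#CCCC[C@]1(OC)CC[C@@H](CCO)OO1 | intermediate
24 | 2-[(3R,6S)-3-[(E)-hexadec-6-en-4-ynyl]-3-methoxy-1,2-dioxan-6-yl]acetaldehyde (not isolated) | CCCCCCCCC/C=C/C#CCCC[C@]1(OC)CC[C@@H](CC=O)OO1 | intermediate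
25 | 2-[(3R,6S)-3-[(E)-hexadec-6-en-4-ynyl]-3-methoxy-1,2-dioxan-6-yl]acetic acid | CCCCCCCCC/C=C/C#CCCC[C@]1(OC)CC[C@@H](CC(=O)O)OO1 | target

## Summary and risks

Total step count: 13. Longest linear sequence: 11 steps (1, 2, 3, 5, 6, 7, 8, 9, 10, 12, 13); steps 4 and 11 prepare the two side fragments.

**Step 10 (key step).**
- What may go wrong: partial ionisation of the activated oxetane would erode the inversion at C6. The Lewis acid could instead ionise the ketal carbon, with loss of methanol or hydrogen peroxide. Intermolecular oxetane opening could compete if dilution is insufficient. In the second stage, ionisation on the peroxide side with loss of the ring could run faster than methoxy exchange, or the equilibrium could be less one-sided than the chair analysis suggests.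
- Fallback (the electrophile is changed from an oxetane to a sulfonate): it sets out from diol 11 and returns at 19. The primary hydroxyl is silylated (TBSCl, imidazole) to (3R)-1-[tert-butyl(dimethyl)silyl]oxy-6-methylidene-11-trimethylsilylundec-10-yn-3-ol F1. The secondary hydroxyl is mesylated to [(3R)-1-[tert-butyl(dimethyl)silyl]oxy-6-methylidene-11-trimethylsilylundec-10-yn-3-yl] methanesulfonate F2. Ozonolysis in methanol then proceeds through the primary ozonide [(3R)-1-[tert-butyl(dimethyl)silyl]oxy-5-[4-(5-trimethylsilylpent-4-ynyl)-1,2,3-trioxolan-4-yl]pentan-3-yl] methanesulfonate F3 and the carbonyl oxide [(3R)-1-[tert-butyl(dimethyl)silyl]oxy-6-oxo-11-trimethylsilylundec-10-yn-3-yl] methanesulfonate O-oxide F4, neither isolated. It gives the hydroperoxy ketal [(3R)-1-[tert-butyl(dimethyl)silyl]oxy-6-hydroperoxy-6-methoxy-11-trimethylsilylundec-10-yn-3-yl] methanesulfonate F5 as both ketal epimers. One equivalent of KOtBu with 18-crown-6 deprotonates the hydroperoxide, which displaces the mesylate intramolecularly with inversion (6-exo-tet). This gives tert-butyl-[2-[(6S)-3-methoxy-3-(5-trimethylsilylpent-4-ynyl)-1,2-dioxan-6-yl]ethoxy]-dimethylsilane F6 as both C3 epimers. TBAF removes both silyl groups to deliver 19 together with 18, and the CSA/methanol stage of step 10 converges the pair on 19. The secondary oxygen of 11 has the same spatial arrangement as the oxetane oxygen of 17, so inversion again gives 6S.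

**Step 9.**
- What may go wrong: over-oxidation of the terminal alkyne once the alkene is consumed, and decomposition or loss of the hydroperoxy ketal during concentration and handling.
- Fallback (no ozone, the peroxide oxygen comes from hydrogen peroxide): it sets out from 14 and returns at 17. Lemieux–Johnson cleavage (OsO4 cat., NaIO4, 2,6-lutidine, dioxane/H2O) proceeds through the diol 2-[2-[(2R)-oxetan-2-yl]ethyl]hept-6-yne-1,2-diol F7 to the ketone 1-[(2R)-oxetan-2-yl]oct-7-yn-3-one F8. HC(OMe)3 in methanol with PPTS gives the dimethyl ketal (2R)-2-(3,3-dimethoxyoct-7-ynyl)oxetane F9. Acid-catalysed exchange of one methoxy group with anhydrous ethereal H2O2 gives the methoxy hydroperoxide 17, again as material of both configurations at C3.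

**Step 13.**
- What may go wrong: attack of the oxidant on the conjugated enyne, and a slow second oxidation stage during which the β-peroxy aldehyde can eliminate and open the ring.
- Fallback (oxidise before the enyne exists): it sets out from 19 and returns at the target 25. The same TEMPO/PhI(OAc)2 oxidation is applied to 19, passing through 2-[(3R,6S)-3-methoxy-3-(pent-4-ynyl)-1,2-dioxan-6-yl]acetaldehyde F10 (not isolated) to 2-[(3R,6S)-3-methoxy-3-(pent-4-ynyl)-1,2-dioxan-6-yl]acetic acid F11. Sonogashira coupling of F11 with 22 (Pd(PPh3)4, CuI, excess Et3N, THF, rt) then gives 25 directly. This removes the enyne from the oxidation but not the elimination risk of the aldehyde, which the smaller substrate should only make easier to outrun.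

## Further compounds

F1 | step 10 | (3R)-1-[tert-butyl(dimethyl)silyl]oxy-6-methylidene-11-trimethylsilylundec-10-yn-3-ol | C[Si](C)(C)C#CCCCC(=C)CC[C@@H](O)CCO[Si](C)(C)C(C)(C)C
F2 | step 10 | [(3R)-1-[tert-butyl(dimethyl)silyl]oxy-6-methylidene-11-trimethylsilylundec-10-yn-3-yl] methanesulfonate | C[Si](C)(C)C#CCCCC(=C)CC[C@@H](OS(C)(=O)=O)CCO[Si](C)(C)C(C)(C)C
F3 | step 10 | [(3R)-1-[tert-butyl(dimethyl)silyl]oxy-5-[4-(5-trimethylsilylpent-4-ynyl)-1,2,3-trioxolan-4-yl]pentan-3-yl] methanesulfonate (both ring epimers) | C[Si](C)(C)C#CCCCC1(COOO1)CC[C@@H](OS(C)(=O)=O)CCO[Si](C)(C)C(C)(C)C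
F4 | step 10 | [(3R)-1-[tert-butyl(dimethyl)silyl]oxy-6-oxo-11-trimethylsilylundec-10-yn-3-yl] methanesulfonate O-oxide | C[Si](C)(C)C#CCCCC(=[O+][O-])CC[C@@H](OS(C)(=O)=O)CCO[Si](C)(C)C(C)(C)C
F5 | step 10 | [(3R)-1-[tert-butyl(dimethyl)silyl]oxy-6-hydroperoxy-6-methoxy-11-trimethylsilylundec-10-yn-3-yl] methanesulfonate (both C6 epimers) | C[Si](C)(C)C#CCCCC(OC)(OO)CC[C@@H](OS(C)(=O)=O)CCO[Si](C)(C)C(C)(C)C
F6 | step 10 | tert-butyl-[2-[(6S)-3-methoxy-3-(5-trimethylsilylpent-4-ynyl)-1,2-dioxan-6-yl]ethoxy]-dimethylsilane (both C3 epimers) | C[Si](C)(C)C#CCCCC1(OC)CC[C@@H](CCO[Si](C)(C)C(C)(C)C)OO1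
F7 | step 9 | 2-[2-[(2R)-oxetan-2-yl]ethyl]hept-6-yne-1,2-diol (both C2 epimers) | C#CCCCC(O)(CO)CC[C@H]1OCC1
F8 | step 9 | 1-[(2R)-oxetan-2-yl]oct-7-yn-3-one | C#CCCCC(=O)CC[C@H]1OCC1
F9 | step 9 | (2R)-2-(3,3-dimethoxyoct-7-ynyl)oxetane | C#CCCCC(OC)(OC)CC[C@H]1OCC1
F10 | step 13 | 2-[(3R,6S)-3-methoxy-3-(pent-4-ynyl)-1,2-dioxan-6-yl]acetaldehyde | C#CCCC[C@]1(OC)CC[C@@H](CC=O)OO1
F11 | step 13 | 2-[(3R,6S)-3-methoxy-3-(pent-4-ynyl)-1,2-dioxan-6-yl]acetic acid | C#CCCC[C@]1(OC)CC[C@@H](CC(=O)O)OO1
A1 | alternative 1 | tert-butyl-[4-(furan-2-yl)butoxy]-diphenylsilane | CC(C)(C)[Si](c1ccccc1)(c1ccccc1)OCCCCc1ccco1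
A2 | alternative 1 | 1-[4-[tert-butyl(diphenyl)silyl]oxybutyl]-2,3,7-trioxabicyclo[2.2.1]hept-5-ene (racemic; one enantiomer drawn) | CC(C)(C)[Si](c1ccccc1)(c1ccccc1)OCCCC[C@]23C=C[C@H](OO2)O3
A3 | alternative 2 | methyl (3S)-10-[tert-butyl(diphenyl)silyl]oxy-3-hydroxy-6-oxodecanoate | CC(C)(C)[Si](c1ccccc1)(c1ccccc1)OCCCCC(=O)CC[C@@H](CC(=O)OC)O
A4 | alternative 2 | methyl 2-[(3R,6S)-3-[4-[tert-butyl(diphenyl)silyl]oxybutyl]-3-hydroxy-1,2-dioxan-6-yl]acetate | CC(C)(C)[Si](c1ccccc1)(c1ccccc1)OCCCC[C@]1(O)CC[C@@H](CC(=O)OC)OO1
A5 | alternative 3 | methyl (3S,12E)-3-hydroperoxy-6,6-dimethoxydocos-12-en-10-ynoate | CCCCCCCCC/C=C/C#CCCCC(OC)(OC)CC[C@@H](CC(=O)OC)OO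
A6 | alternative 3 | methyl 2-[(3R,6S)-3-[(E)-hexadec-6-en-4-ynyl]-3-methoxy-1,2-dioxan-6-yl]acetate | CCCCCCCCC/C=C/C#CCCC[C@]1(OC)CC[C@@H](CC(=O)OC)OO1
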